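**Strategy**

Everything rests on removing the two C2 methylenes. Each cyclopropane (C1–C2–C3 on ring A) is disconnected to a C1=C3 alkene, which reveals a twofold-symmetric, twelve-membered bis-cyclopentadiene. The key step exploits that C2 is a bare methylene bonded only to C1 and C3, and that C1=C3 is the only 1,2-disubstituted alkene of each trienone, the one most remote from the C8 carbonyl (C4=C5 is tetrasubstituted, C6=C7 is the enone bond). One zinc-carbenoid operation therefore forms four C–C bonds, two rings and four stereocentres. The precursor is the Negishi cyclodimer of a bicyclic dienyl triflate/alkylzinc monomer whose C9 oxygens are pseudo-axial (9α) silyl ethers that shield the face opposite the C14 methyl.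

Key step: step 16

Remarks on the chemistry
- Numbering: lindenane numbering is used for all bicyclic and macrocyclic compounds. Ring A = C1, C3, C4, C5, C10 (C2 is the CH2 added in step 16); ring B = C5–C10; C14 = CH3 on C10; C15 = CH2 on C4; C11 carries C13 (CH3) and C12 (CO2CH3). β is the face that carries C14, α the opposite face. C11 is R in every compound that contains it.
- Design of the key-step substrate: the natural 9β-oxygen is pseudo-equatorial and leaves the α face of C1=C3 open. A free C9 hydroxyl lies on the α side of the ring A plane in either configuration and would guide zinc to the wrong face. The route therefore carries the pseudo-axial 9α silyl ether, which is what enolate hydroxylation should give kinetically, through step 16. The natural 9β-OH is restored in step 17. Compounds 21 and 23 have the required skeletons and differ from the natural series only at C9/C9′.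
- Assumption: the enantiomer of the oxazaborolidinium catalyst in step 8 is chosen by the selection rules for 2-substituted quinones; if the sense proves opposite, its enantiomer is used and nothing else changes.

**Route**

Step 1
Reactants: 1 methyl (R)-3-hydroxybutanoate
Product: 2 methyl (2R,3R)-3-hydroxy-2-methylbutanoate
Conditions: LDA (2.2 equiv), THF, −78 → −20 °C; MeI, −78 → 0 °C
Reagents that add atoms: iodomethane, CI
Why: Fráter–Seebach alkylation, in which the chelated dianion is methylated anti to the C3 methyl to give the anti ester; the new C2 centre is transient because it is re-enolised in step 2.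

Step 2
Reactants: 2 methyl (2R,3R)-3-hydroxy-2-methylbutanoate
Product: 3 methyl (2R,3R)-3-hydroxy-2-(iodomethyl)-2-methylbutanoate
Conditions: LDA (2.2 equiv), THF, −78 → −20 °C; CH2I2, DMPU, −78 → −20 °C; AcOH quench at −20 °C
Reagents that add atoms: diiodomethane, ICI
Why: Second Fráter–Seebach alkylation, in which the tetrasubstituted chelated enolate is iodomethylated (an established alkylation of hindered ester enolates) anti to the C3 methyl, setting the quaternary carbon (future C11, R); the product has no α-hydrogen, so the iodide cannot eliminate.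

Step 3
Reactants: 3 methyl (2R,3R)-3-hydroxy-2-(iodomethyl)-2-methylbutanoate
Product: 4 methyl (R)-2-(iodomethyl)-2-methyl-3-oxobutanoate
Conditions: Dess–Martin periodinane, CH2Cl2, rt
Reagents that add atoms: none
Why: Dess–Martin oxidation removes the controlling carbinol centre and gives a β-keto ester whose quaternary centre cannot epimerise.

Step 4
Reactants: 4 methyl (R)-2-(iodomethyl)-2-methyl-3-oxobutanoate
Product: 5 methyl (R)-2-(iodomethyl)-2-methyl-3-(trifluoromethylsulfonyloxy)but-3-enoate
Conditions: KHMDS, THF, −78 °C; PhNTf2, −78 → 0 °C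
Reagents that add atoms: N-phenylbis(trifluoromethanesulfonimide), O=S(=O)(N(c1ccccc1)S(=O)(=O)C(F)(F)F)C(F)(F)F
Why: Kinetic enolisation of the methyl ketone (its only enolisable side) and O-sulfonylation give the 1,1-disubstituted enol triflate; the neopentyl iodide is inert to the cold enolate.

Step 5
Reactants: 5 methyl (R)-2-(iodomethyl)-2-methyl-3-(trifluoromethylsulfonyloxy)but-3-enoate
Product: 7 methyl (R)-2-(iodomethyl)-2-methyl-3-methylidene-4-oxopentanoate, via 2-ethoxydiene 6 (not isolated)
Conditions: CH2=C(OEt)SnBu3, Pd(PPh3)4 (5 mol%), LiCl, THF, 65 °C; then 1 M HCl, THF, rt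
Reagents that add atoms: tributyl(1-ethoxyvinyl)stannane, CCOC(=C)[Sn](CCCC)(CCCC)CCCC; water, O
Why: Stille coupling of the enol triflate with an acetyl-anion equivalent, then acid hydrolysis of the enol ether, gives the α-methylene ketone; Pd(PPh3)4 does not insert into the neopentyl iodide.

Step 6
Reactants: 7 methyl (R)-2-(iodomethyl)-2-methyl-3-methylidene-4-oxopentanoate
Product: 8 methyl (R)-2-(iodomethyl)-2-methyl-3-methylidene-4-(triisopropylsilyloxy)pent-4-enoate
Conditions: TIPSOTf, Et3N, CH2Cl2, 0 °C
Reagents that add atoms: triisopropylsilyl triflate, CC(C)[Si](OS(=O)(=O)C(F)(F)F)(C(C)C)C(C)C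
Why: Soft enolisation and O-silylation of the methyl ketone give the 2-silyloxy-1,3-diene (C6=C7–C8(OTIPS)=C9).

Step 7
Reactants: 9 3-methylcyclopent-2-en-1-one
Product: 10 4-methylcyclopent-4-ene-1,3-dione
Conditions: Rh2(cap)4 (1 mol%), t-BuOOH (70% aq), 1,2-dichloroethane, 40 °C
Reagents that add atoms: tert-butyl hydroperoxide, CC(C)(C)OO
Why: Catalytic allylic C–H oxidation of the γ-methylene of an enone to the ene-dione.

Step 8
Reactants: 8 methyl (R)-2-(iodomethyl)-2-methyl-3-methylidene-4-(triisopropylsilyloxy)pent-4-enoate; 10 4-methylcyclopent-4-ene-1,3-dione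
Product: 11 cis-fused dione adduct (5β-H; 10β-CH3; C7=C8–OTIPS)
Conditions: (S)-B-(o-tolyl) diphenylprolinol oxazaborolidine·Tf2NH (20 mol%), CH2Cl2, −78 → −40 °C
Reagents that add atoms: none
Why: Enantioselective Diels–Alder reaction under chiral oxazaborolidinium catalysis, in which the catalyst binds the C4 carbonyl (its α-carbon C5 bears H) so that the nucleophilic C9 of the silyloxydiene bonds to the methyl-bearing C10 and C6 to C5; suprafacial addition makes H-5 and C14 cis, the catalyst face fixes their absolute configuration, and C11 is a remote spectator.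

Step 9
Reactants: 11 cis-fused dione adduct (crude)
Product: 12 C4 enol triflate (C3=C4(OTf)–C1=O)
Conditions: PhNTf2, Et3N, DMAP (cat.), CH2Cl2, 0 °C
Reagents that add atoms: N-phenylbis(trifluoromethanesulfonimide), O=S(=O)(N(c1ccccc1)S(=O)(=O)C(F)(F)F)C(F)(F)F
Why: O-Sulfonylation of the cyclic 1,3-dione enolate should occur at the less hindered C4 oxygen (C1=O is flanked by the quaternary C10), which gives the β-triflyloxy enone and already places the coupling handle on C4.

Step 10
Reactants: 12 C4 enol triflate
Product: 13 C1 allylic alcohol (C1 configuration immaterial)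
Conditions: DIBAL-H (1.2 equiv), CH2Cl2, −78 °C; MeOH then Rochelle salt at −78 °C
Reagents that add atoms: none
Why: 1,2-Reduction of the activated enone carbonyl by DIBAL-H, faster than attack on the hindered methyl ester; the cold quench of the aluminium alkoxide avoids fragmentation of the vinylogous acyl triflate, and the C1 centre is lost in step 12.

Step 11
Reactants: 13 C1 allylic alcohol
Product: 14 ring B enone (C6=C7–C8=O; C1–OH; C3=C4(OTf))
Conditions: DDQ, 2,6-lutidine, MeCN/CH2Cl2, 0 °C → rt
Reagents that add atoms: none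
Why: DDQ dehydrogenation of the silyl enol ether (hydride abstraction from allylic C6–H, then loss of silyl) gives the C6=C7 enone regiospecifically, since only abstraction at C6 gives an oxygen-stabilised cation.

Step 12
Reactants: 14 ring B enone
Product: 16 dienyl triflate (C1=C3; C4(OTf)=C5; C6=C7–C8=O), via C1 mesylate 15 (not isolated)
Conditions: MsCl, Et3N, CH2Cl2, −30 °C; then DBU, −30 → 0 °C
Reagents that add atoms: none
Why: Mesylation followed by base-induced 1,4-elimination (vinylogous E1cB), in which DBU removes H-5 (γ to the new enone) and the C1 mesylate leaves through C3=C4, giving a cyclopentadiene that cannot isomerise because C10 is quaternary.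

Step 13
Reactants: 16 dienyl triflate
Product: 17 9α-hydroxy dienyl triflate
Conditions: NaHMDS, THF, −78 °C; 2-(phenylsulfonyl)-3-phenyloxaziridine, −78 °C; AcOH
Reagents that add atoms: 2-(phenylsulfonyl)-3-phenyloxaziridine, O=S(=O)(N1OC1c1ccccc1)c1ccccc1
Why: Enolate hydroxylation with an N-sulfonyloxaziridine (C9 is the only enolisable position of the C8 ketone), in which the oxidant approaches C9 anti to the pseudo-axial C14 methyl on C10 and sets the pseudo-axial 9α-hydroxyl.

Step 14
Reactants: 17 9α-hydroxy dienyl triflate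
Product: 18 9α-triisopropylsilyloxy monomer
Conditions: TIPSOTf, 2,6-lutidine, CH2Cl2, 0 °C → rt
Reagents that add atoms: triisopropylsilyl triflate, CC(C)[Si](OS(=O)(=O)C(F)(F)F)(C(C)C)C(C)C
Why: Silylation of the hindered secondary alcohol with the silyl triflate removes the zinc-directing hydroxyl and installs the α-face shield needed in step 16.

Step 15
Reactants: 18 9α-triisopropylsilyloxy monomer (two molecules)
Product: 21 bis-cyclopentadiene macrocycle (9α,9′α-bis-OTIPS), via organozinc monomer 19 (not isolated), via linear dimer 20 (not isolated)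
Conditions: Zn dust (activated), LiCl, THF, 40 °C; then slow addition to Pd2(dba)3 (5 mol%), SPhos (12 mol%), THF/NMP, 55 °C, 2 mM
Reagents that add atoms: none
Why: Zinc insertion gives a stabilised zinc homoenolate and Negishi C(sp3)–C(sp2) coupling with the dienyl triflate occurs head-to-tail twice; the alkylpalladium has no β-hydrogen (C11 is quaternary), the monomer cannot close on itself because C4 and C7 are held s-trans, and slow addition favours closure of the linear dimer to the twelve-membered ring.

Step 16
Reactants: 21 bis-cyclopentadiene macrocycle (9α,9′α-bis-OTIPS)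
Product: 23 9,9′-di-epi-cycloshizukaol A bis(triisopropylsilyl) ether, via mono-cyclopropane 22 (not isolated)
Conditions: Et2Zn, CF3CO2H, CH2I2 (6 equiv each), CH2Cl2, 0 °C → rt
Reagents that add atoms: diiodomethane, ICI
Why: The zinc carbenoid ICH2ZnO2CCF3 transfers CH2 to C1=C3 in a concerted, stereospecific [2+1] addition through a butterfly transition state, the closest known reaction type being the Simmons–Smith cyclopropanation (trifluoroacetate-modified carbenoid) of the least substituted alkene of cyclic dienes and polyenones. Each three-membered ring is closed by this cheletropic-type syn addition, which forms C1–C2 and C2–C3 in the same event and necessarily gives the cis-fused bicyclo[3.1.0]hexene. The configuration at C1 and C3 follows from the face of attack, which the C9 substituent controls: the 9α-silyloxy group is pseudo-axial and sits over the α face of ring A next to C1, whereas the β face carries only the C14 methyl, so CH2 should enter syn to C14. Silylation is essential, because a free C9 hydroxyl would deliver the zinc reagent to the α face. Site selectivity is also required and is secured by the substrate, since C4=C5 is tetrasubstituted and C6=C7 is the enone alkene, leaving C1=C3 as the most electron-rich and accessible bond of each trienone. The two ring A units are remote from each other and react independently, so the second transfer repeats the first.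

Step 17
Reactants: 23 9,9′-di-epi-cycloshizukaol A bis(triisopropylsilyl) ether
Product: 25 cycloshizukaol A, via 9,9′-di-epi-cycloshizukaol A 24 (not isolated)
Conditions: TBAF, THF, 0 °C → rt; then DBU (0.5 equiv), rt; AcOH
Reagents that add atoms: none
Why: Fluoride cleavage of the silyl ethers, then base-mediated epimerisation of the α-ketol through the enediolate (C9 is the only enolisable carbon), in which reprotonation anti to the C14 methyl gives the pseudo-equatorial 9β-hydroxyl that is also the thermodynamic epimer because it hydrogen-bonds to the C8 carbonyl.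

**Compound list**

1 | methyl (R)-3-hydroxybutanoate | C[C@@H](O)CC(=O)OC | starting material
2 | methyl (2R,3R)-3-hydroxy-2-methylbutanoate | C[C@@H](O)[C@@H](C)C(=O)OC | intermediate
3 | methyl (2R,3R)-3-hydroxy-2-(iodomethyl)-2-methylbutanoate | C[C@@H](O)[C@](C)(C(=O)OC)CI | intermediate
4 | methyl (R)-2-(iodomethyl)-2-methyl-3-oxobutanoate | CC(=O)[C@](C)(C(=O)OC)CI | intermediate
5 | methyl (R)-2-(iodomethyl)-2-methyl-3-(trifluoromethylsulfonyloxy)but-3-enoate | C=C(OS(=O)(=O)C(F)(F)F)[C@](C)(C(=O)OC)CI | intermediate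
6 | methyl (R)-4-ethoxy-2-(iodomethyl)-2-methyl-3-methylidenepent-4-enoate (2-ethoxydiene, formed in situ) | C=C(OCC)C(=C)[C@](C)(C(=O)OC)CI | intermediate
7 | methyl (R)-2-(iodomethyl)-2-methyl-3-methylidene-4-oxopentanoate | C=C(C(C)=O)[C@](C)(C(=O)OC)CI | intermediate
8 | methyl (R)-2-(iodomethyl)-2-methyl-3-methylidene-4-(triisopropylsilyloxy)pent-4-enoate | C=C(C(=C)O[Si](C(C)C)(C(C)C)C(C)C)[C@](C)(C(=O)OC)CI | intermediate
9 | 3-methylcyclopent-2-en-1-one | CC1=CC(=O)CC1 | starting material
10 | 4-methylcyclopent-4-ene-1,3-dione | CC1=CC(=O)CC1=O | intermediate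
11 | cis-fused Diels–Alder adduct: ring A C1(=O)–C3H2–C4(=O); H-5 and C14 methyl both β; ring B C6H2–C7=C8(OTIPS)–C9H2; C7 bears (R)-C11(CH3)(CO2CH3)CH2I | O=C1[C@H]2CC([C@](C)(C(=O)OC)CI)=C(O[Si](C(C)C)(C(C)C)C(C)C)C[C@@]2(C)C(=O)C1 | intermediate
12 | C4 enol triflate of 11: C3=C4(OTf) conjugated to C1=O; rest as 11 | FC(F)(F)S(=O)(=O)OC1[C@H]2CC([C@](C)(C(=O)OC)CI)=C(O[Si](C(C)C)(C(C)C)C(C)C)C[C@@]2(C)C(=O)C=1 | intermediate
13 | C1 allylic alcohol of 12 (C1 configuration immaterial, not specified) | FC(F)(F)S(=O)(=O)OC1[C@H]2CC([C@](C)(C(=O)OC)CI)=C(O[Si](C(C)C)(C(C)C)C(C)C)C[C@@]2(C)C(O)C=1 | intermediate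
14 | ring B enone: C6=C7–C8=O, C9H2; C1–OH; C3=C4(OTf); H-5 β | FC(F)(F)S(=O)(=O)OC1[C@H]2C=C([C@](C)(C(=O)OC)CI)C(=O)C[C@@]2(C)C(O)C=1 | intermediate
15 | C1 methanesulfonate of 14 (formed in situ) | FC(F)(F)S(=O)(=O)OC1[C@H]2C=C([C@](C)(C(=O)OC)CI)C(=O)C[C@@]2(C)C(OS(C)(=O)=O)C=1 | intermediate
16 | dienyl triflate: C1=C3, C4(OTf)=C5, C6=C7, C8=O, C9H2; 10β-CH3; (R)-C11 with CH2I | FC(F)(F)S(=O)(=O)OC1=C2C=C([C@](C)(C(=O)OC)CI)C(=O)C[C@@]2(C)C=C1 | intermediate
17 | 9α-hydroxy derivative of 16 (OH pseudo-axial, trans to C14) | FC(F)(F)S(=O)(=O)OC1=C2C=C([C@](C)(C(=O)OC)CI)C(=O)[C@@H](O)[C@@]2(C)C=C1 | intermediate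
18 | 9α-triisopropylsilyl ether of 17 (monomer) | FC(F)(F)S(=O)(=O)OC1=C2C=C([C@](C)(C(=O)OC)CI)C(=O)[C@@H](O[Si](C(C)C)(C(C)C)C(C)C)[C@@]2(C)C=C1 | intermediate
19 | alkylzinc iodide of 18 (C15H2ZnI, formed in situ) | FC(F)(F)S(=O)(=O)OC1=C2C=C([C@](C)(C(=O)OC)C[Zn]I)C(=O)[C@@H](O[Si](C(C)C)(C(C)C)C(C)C)[C@@]2(C)C=C1 | intermediate
20 | linear head-to-tail dimer: one C15–C4′ bond; terminal C4–OTf and terminal C15H2ZnI (formed in situ) | FC(F)(F)S(=O)(=O)OC1=C2C=C([C@](C)(C(=O)OC)CC3=C4C=C([C@](C)(C(=O)OC)C[Zn]I)C(=O)[C@@H](O[Si](C(C)C)(C(C)C)C(C)C)[C@@]4(C)C=C3)C(=O)[C@@H](O[Si](C(C)C)(C(C)C)C(C)C)[C@@]2(C)C=C1 | intermediate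
21 | 2,2′-bisnor macrocycle: twelve-membered bis-cyclopentadiene (C1=C3 in both ring A units), 9α,9′α-bis(triisopropylsilyloxy) | COC(=O)[C@]1(C)CC2=C3C=C(C(=O)[C@@H](O[Si](C(C)C)(C(C)C)C(C)C)[C@@]3(C)C=C2)[C@](C)(C(=O)OC)CC2=C3C=C1C(=O)[C@@H](O[Si](C(C)C)(C(C)C)C(C)C)[C@@]3(C)C=C2 | intermediate
22 | mono-cyclopropane: one ring A 1β,3β-methano (C2 syn to C14), the other still C1=C3 (formed in situ) | COC(=O)[C@]1(C)CC2=C3C=C(C(=O)[C@@H](O[Si](C(C)C)(C(C)C)C(C)C)[C@@]3(C)[C@@H]3C[C@H]23)[C@](C)(C(=O)OC)CC2=C3C=C1C(=O)[C@@H](O[Si](C(C)C)(C(C)C)C(C)C)[C@@]3(C)C=C2 | intermediate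
23 | 9,9′-di-epi-cycloshizukaol A bis(triisopropylsilyl) ether | COC(=O)[C@]1(C)CC2=C3C=C(C(=O)[C@@H](O[Si](C(C)C)(C(C)C)C(C)C)[C@@]3(C)[C@@H]3C[C@H]23)[C@](C)(C(=O)OC)CC2=C3C=C1C(=O)[C@@H](O[Si](C(C)C)(C(C)C)C(C)C)[C@@]3(C)[C@@H]1C[C@H]21 | intermediate
24 | 9,9′-di-epi-cycloshizukaol A (formed in situ) | COC(=O)[C@]1(C)CC2=C3C=C(C(=O)[C@@H](O)[C@@]3(C)[C@@H]3C[C@H]23)[C@](C)(C(=O)OC)CC2=C3C=C1C(=O)[C@@H](O)[C@@]3(C)[C@@H]1C[C@H]21 | intermediate
25 | cycloshizukaol A | COC(=O)[C@]1(C)CC2=C3C=C(C(=O)[C@H](O)[C@@]3(C)[C@@H]3C[C@H]23)[C@](C)(C(=O)OC)CC2=C3C=C1C(=O)[C@H](O)[C@@]3(C)[C@@H]1C[C@H]21 | target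

**Step count**

Total: 17 steps. Longest linear sequence: 16 steps (steps 1–6 and 8–17); step 7 is a one-step side branch.

**Steps most likely to fail**

1. Step 16. The methylene may be delivered to the α face at one or both ring A units, or the second transfer may stall, giving diastereomers that are hard to separate on the macrocycle. The fallback moves the transfer ahead of macrocyclisation. Setting out from 18, the same zinc carbenoid is applied to the single C1=C3 bond to give the 1β,3β-methano monomer F1, whose β-diastereomer is purified. Zinc insertion gives the cyclopropanated organozinc F2, and palladium-catalysed head-to-tail coupling through the cyclopropanated linear dimer F3, under the conditions of step 15, closes the ring. The route is rejoined at 23.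

2. Step 15. Open-chain oligomerisation may outrun closure of the twelve-membered ring, or slow transmetalation of the neopentyl zinc may lead to protodemetalation. The fallback is a stepwise assembly. Organozinc 19 is cross-coupled at normal concentration with a threefold excess of 18 (Pd(PPh3)4, which leaves the alkyl iodide untouched) to give the linear iodide–triflate dimer F4, and the excess 18 is recovered. Zinc insertion into F4 gives 20, which is then cyclised on its own under high dilution. The route is rejoined at 21.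

3. Step 17. Equilibration at C9 may be incomplete or may not favour the natural epimer, leaving 9-epimers in the final product. The fallback is an oxidation–reduction sequence. Setting out from 24 (isolated after buffered fluoride, HF·pyridine), Dess–Martin oxidation gives the bis(8,9-dione) F5. Reduction with NaBH4/CeCl3 at −78 °C should take the non-conjugated C9 carbonyls first, with hydride entering from the α face, anti to the C14 methyl and the β-cyclopropane. The route is rejoined at 25.

Further compounds
F1 | step 16 | 1β,3β-methano monomer (cyclopropanated 18: C4 triflate, CH2I, 9α-OTIPS) | FC(F)(F)S(=O)(=O)OC1=C2C=C([C@](C)(C(=O)OC)CI)C(=O)[C@@H](O[Si](C(C)C)(C(C)C)C(C)C)[C@@]2(C)[C@@H]2C[C@H]12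
F2 | step 16 | cyclopropanated organozinc (C15H2ZnI) | FC(F)(F)S(=O)(=O)OC1=C2C=C([C@](C)(C(=O)OC)C[Zn]I)C(=O)[C@@H](O[Si](C(C)C)(C(C)C)C(C)C)[C@@]2(C)[C@@H]2C[C@H]12
F3 | step 16 | cyclopropanated linear dimer (terminal C4–OTf, terminal C15H2ZnI) | FC(F)(F)S(=O)(=O)OC1=C2C=C([C@](C)(C(=O)OC)CC3=C4C=C([C@](C)(C(=O)OC)C[Zn]I)C(=O)[C@@H](O[Si](C(C)C)(C(C)C)C(C)C)[C@@]4(C)[C@@H]4C[C@H]34)C(=O)[C@@H](O[Si](C(C)C)(C(C)C)C(C)C)[C@@]2(C)[C@@H]2C[C@H]12
F4 | step 15 | linear iodide–triflate dimer (terminal C4–OTf, terminal C15H2I) | FC(F)(F)S(=O)(=O)OC1=C2C=C([C@](C)(C(=O)OC)CC3=C4C=C([C@](C)(C(=O)OC)CI)C(=O)[C@@H](O[Si](C(C)C)(C(C)C)C(C)C)[C@@]4(C)C=C3)C(=O)[C@@H](O[Si](C(C)C)(C(C)C)C(C)C)[C@@]2(C)C=C1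
F5 | step 17 | bis(8,9-dione) (9,9′-didehydro-cycloshizukaol A) | COC(=O)[C@]1(C)CC2=C3C=C(C(=O)C(=O)[C@@]3(C)[C@@H]3C[C@H]23)[C@](C)(C(=O)OC)CC2=C3C=C1C(=O)C(=O)[C@@]3(C)[C@@H]1C[C@H]21
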